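**Retrosynthetic overview**

1. Target 18 ⇐ methyl ester 16 ⇐ 3-methoxy-1,2-dioxane 15 (C3–CH2 bond: silyl ketene acetal adds to the C3 peroxycarbenium ion) ⇐ 3,6-dimethoxy-1,2-dioxane 14 (C6–CH3 bond: methyl transfer to the C6 peroxycarbenium ion).
2. 14 ⇐ cyclobutene 11 by ozonolytic ring expansion: the O1–O2 unit is inserted into the C3=C6 double bond of the four-membered carbocycle C3–C4–C5–C6, which becomes the six-membered 1,2-dioxane in one operation.
3. Enabling feature: the two peroxide-bearing ring carbons C3 and C6 are joined through C4–C5, and each carries one axial carbon substituent (CH2CO2H at C3, CH3 at C6, trans to each other) that can enter as a nucleophile. Removing both leaves a peroxide at the 1,4-dicarbonyl level, i.e. the methanol-trapped ozonolysis product of a cyclobutene whose only stereocentre is C4; the two methoxy groups are the temporary oxidation level and leave again in steps 8 and 9.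
4. 11 ⇐ Negishi coupling of alkyl iodide 6 with enol triflate 9 (desymmetrised 3-methylcyclobutanone); 6 ⇐ (R)-citronellyl bromide, whose C10 skeleton maps onto C1'–C8' of the side chain including both methyl branches.
5. Ring order: the cyclobutene (from purchased cyclobutanone) first, then the 1,2-dioxane from it in step 7; no other ring is formed.

Key step: step 7

Remark on the chemistry: the enantiomer of the PHOX ligand (step 3) and of the lithium amide (step 5) is taken to be the one that gives the configuration drawn, by analogy with related substrates; if the sense of induction is opposite, the mirror-image ligand or base is used.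

**Route**

Step 1
Reactants: 1 (R)-citronellyl bromide [(6R)-8-bromo-2,6-dimethyloct-2-ene]; 2 2-phenylethylmagnesium chloride
Product: 3 [(5S)-5,9-dimethyldec-8-en-1-yl]benzene
Conditions: Li2CuCl4 (3 mol %), THF/NMP, 0 °C → rt
Reagents that add atoms: none
Why: Copper-catalysed alkyl–alkyl Grignard cross-coupling of a primary bromide should join C8' and C9' of the side chain without touching the citronellyl stereocentre (the future C6') or the trisubstituted alkene.

Step 2
Reactants: 3 [(5S)-5,9-dimethyldec-8-en-1-yl]benzene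
Product: 4 (2E,6S)-2,6-dimethyl-10-phenyldec-2-en-1-ol
Conditions: SeO2 (0.3 equiv), t-BuOOH (3 equiv), salicylic acid (cat.), CH2Cl2, rt
Reagents that add atoms: tert-butyl hydroperoxide, CC(C)(C)OO (terminal oxidant); selenium dioxide, O=[Se]=O (catalytic oxygen carrier)
Why: Riley allylic oxidation (ene reaction, then [2,3]-sigmatropic shift) is expected to hydroxylate selectively the (E)-methyl group of the isopropylidene terminus, giving the (E)-allylic alcohol and leaving the existing stereocentre alone.

Step 3
Reactants: 4 (2E,6S)-2,6-dimethyl-10-phenyldec-2-en-1-ol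
Product: 5 (2R,6S)-2,6-dimethyl-10-phenyldecan-1-ol
Conditions: [Ir(cod)(PHOX)]BArF (1 mol %), H2 (50 bar), CH2Cl2, rt
Reagents that add atoms: none
Why: Iridium–P,N-catalysed asymmetric hydrogenation of a trisubstituted (E)-allylic alcohol should set the new C2 stereocentre (R) by catalyst control of the alkene face, independent of the remote C6 centre and without reducing the arene.

Step 4
Reactants: 5 (2R,6S)-2,6-dimethyl-10-phenyldecan-1-ol
Product: 6 [(5S,9R)-10-iodo-5,9-dimethyldecyl]benzene
Conditions: I2, PPh3, imidazole, CH2Cl2, 0 °C → rt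
Reagents that add atoms: iodine, II
Why: Appel-type iodination proceeds by SN2 displacement at the primary carbon, so the adjacent methyl-bearing stereocentre is not affected.

Step 5
Reactants: 7 3-methylcyclobutan-1-one
Product: 9 (3S)-3-methylcyclobut-1-en-1-yl trifluoromethanesulfonate, via lithium enolate 8 (not isolated)
Conditions: (R,R)-bis(1-phenylethyl)amine, n-BuLi, LiCl, THF, −100 °C; then PhNTf2, −100 → −20 °C (product kept as a solution, volatile)
Reagents that add atoms: N-phenylbis(trifluoromethanesulfonimide), O=S(=O)(N(c1ccccc1)S(=O)(=O)C(F)(F)F)C(F)(F)F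
Why: Desymmetrisation by enantioselective deprotonation with a chiral lithium amide removes one of the two enantiotopic α-methylene protons, so C3 becomes a stereocentre (S, chosen by the base enantiomer) without any bond to it being formed, and O-triflation of the enolate fixes the double bond next to it.

Step 6
Reactants: 6 [(5S,9R)-10-iodo-5,9-dimethyldecyl]benzene; 9 (3S)-3-methylcyclobut-1-en-1-yl trifluoromethanesulfonate
Product: 11 [(5S,9R)-5,9-dimethyl-10-[(3S)-3-methylcyclobut-1-en-1-yl]decyl]benzene, via alkylzinc iodide 10 (not isolated)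
Conditions: Zn dust (activated), LiCl, THF, 40 °C; then 9, Pd(OAc)2 (2 mol %), SPhos (4 mol %), THF, rt
Reagents that add atoms: none
Why: Zinc insertion into the primary C–I bond followed by Negishi sp3–sp2 cross-coupling with the alkenyl triflate forms the C6–C1' bond; no stereocentre takes part and oxidative addition to the strained enol triflate should be fast at room temperature.

Step 7
Reactants: 11 [(5S,9R)-5,9-dimethyl-10-[(3S)-3-methylcyclobut-1-en-1-yl]decyl]benzene
Product: 14 (4S)-6-[(2R,6S)-2,6-dimethyl-10-phenyldecyl]-3,6-dimethoxy-4-methyl-1,2-dioxane (epimers at C3 and C6), via 6-methoxy-1,2-dioxan-3-ol 12 (not isolated), via 3-methoxy-1,2-dioxan-6-ol 13 (not isolated)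
Conditions: O3, CH2Cl2/MeOH (4:1), −78 °C (Sudan Red 7B end-point); N2 purge; then HC(OMe)3, p-TsOH·H2O (5 mol %), −78 → 0 °C
Reagents that add atoms: ozone, [O-][O+]=O; methanol, CO
Why: Ozone adds to the only C=C bond ([3+2] cycloaddition) and the primary ozonide cycloreverts (Criegee mechanism) to a carbonyl oxide and a carbonyl group that stay linked through C4–C5; methanol traps the carbonyl oxide as an α-methoxy hydroperoxide, its OOH group adds to the tethered carbonyl group, and acid with orthoformate turns the remaining hemiacetal OH into OMe. The closest known reaction type is the ozonolysis of cycloalkenes in methanol, which gives cyclic peroxy hemiacetals when the ring size allows, as it does at the 1,4-dicarbonyl level here (compare the stable 1,2-dioxane-3,6-diols of 1,4-diketones). The one ring that closes is the 1,2-dioxane, by 6-exo-trig addition of the hydroperoxide oxygen to the C=O group, so the four-membered carbocycle is expanded by the two peroxide oxygens placed between its former sp2 carbons. The new stereocentres C3 and C6 are acetal centres that form without control, which is harmless because both are made planar again in steps 8 and 9, while the C4 methyl stereocentre is not touched. The step needs chemoselectivity for the strained trisubstituted alkene over the phenyl ring (secured by the far higher rate of alkene ozonation at −78 °C and the dye end-point) and tolerance of both directions of primary-ozonide cleavage (secured because 12 and 13 converge on bis-acetal 14).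

Step 8
Reactants: 14 (4S)-6-[(2R,6S)-2,6-dimethyl-10-phenyldecyl]-3,6-dimethoxy-4-methyl-1,2-dioxane
Product: 15 (4S,6R)-6-[(2R,6S)-2,6-dimethyl-10-phenyldecyl]-3-methoxy-4,6-dimethyl-1,2-dioxane (C3 epimers)
Conditions: AlMe3 (3 equiv), TMSOTf (0.3 equiv), CH2Cl2, −78 °C; Rochelle salt work-up
Reagents that add atoms: trimethylaluminium, C[Al](C)C
Why: Proposed new method: TMSOTf/AlMe3 should ionise the ketal methoxy group at C6 in preference to the acetal at C3, giving a tertiary peroxycarbenium ion to which the aluminate transfers methyl along the axial trajectory of the half-chair that keeps the C4 methyl pseudo-equatorial, so the new C6 methyl ends axial and trans to the C4 methyl (6R) with the long chain equatorial; the closest known reaction types are the C-methylation of ketals and glycosyl donors with AlMe3 through oxocarbenium ions and the allylation or Mukaiyama-type alkylation of peroxyketals through peroxycarbenium ions, and the O–O bond is expected to survive because ionisation at −78 °C should be much faster than attack of the organoaluminium on a dialkyl peroxide.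

Step 9
Reactants: 15 (4S,6R)-6-[(2R,6S)-2,6-dimethyl-10-phenyldecyl]-3-methoxy-4,6-dimethyl-1,2-dioxane
Product: 16 methyl 2-[(3S,4S,6R)-6-[(2R,6S)-2,6-dimethyl-10-phenyldecyl]-4,6-dimethyl-1,2-dioxan-3-yl]acetate
Conditions: 1-methoxy-1-(trimethylsilyloxy)ethene (3 equiv), TMSOTf (0.5 equiv), CH2Cl2, −78 °C
Reagents that add atoms: 1-methoxy-1-(trimethylsilyloxy)ethene, C=C(OC)O[Si](C)(C)C
Why: Mukaiyama-type addition of a silyl ketene acetal to the peroxycarbenium ion from a cyclic methoxy peroxyacetal (a known reaction of 3-alkoxy-1,2-dioxolanes and 1,2-dioxan-3-yl esters) should occur axially on the half-chair that keeps the C4 methyl and the C6 chain pseudo-equatorial, anti to the axial C6 methyl, which sets C3 (S) cis to both and makes the two C3 epimers of 15 converge.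

Step 10
Reactants: 16 methyl 2-[(3S,4S,6R)-6-[(2R,6S)-2,6-dimethyl-10-phenyldecyl]-4,6-dimethyl-1,2-dioxan-3-yl]acetate
Product: 18 2-[(3S,4S,6R)-6-[(2R,6S)-2,6-dimethyl-10-phenyldecyl]-4,6-dimethyl-1,2-dioxan-3-yl]acetic acid, via lithium carboxylate 17 (not isolated)
Conditions: LiOH·H2O (3 equiv), THF/H2O (3:1), 0 °C; then 1 M HCl to pH 3
Reagents that add atoms: lithium hydroxide, [Li+].[OH-]
Why: Saponification of the methyl ester at 0 °C is the usual last step for 1,2-dioxane-3-acetic acids; no stereocentre is involved and short, cold contact with base limits Kornblum–DeLaMare or retro-Michael opening of the peroxide.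

**Compound list**

1 | (R)-citronellyl bromide, (6R)-8-bromo-2,6-dimethyloct-2-ene | C[C@@H](CCBr)CCC=C(C)C | starting material
2 | 2-phenylethylmagnesium chloride | Cl[Mg]CCc1ccccc1 | starting material
3 | [(5S)-5,9-dimethyldec-8-en-1-yl]benzene | C[C@@H](CCCCc1ccccc1)CCC=C(C)C | intermediate
4 | (2E,6S)-2,6-dimethyl-10-phenyldec-2-en-1-ol | C[C@@H](CCCCc1ccccc1)CC/C=C(\C)CO | intermediate
5 | (2R,6S)-2,6-dimethyl-10-phenyldecan-1-ol | C[C@@H](CCCCc1ccccc1)CCC[C@@H](C)CO | intermediate
6 | [(5S,9R)-10-iodo-5,9-dimethyldecyl]benzene | C[C@@H](CCCCc1ccccc1)CCC[C@@H](C)CI | intermediate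
7 | 3-methylcyclobutan-1-one | CC1CC(=O)C1 | starting material
8 | lithium (3S)-3-methylcyclobut-1-en-1-olate | C[C@@H]1C=C([O-])C1.[Li+] | intermediate (not isolated)
9 | (3S)-3-methylcyclobut-1-en-1-yl trifluoromethanesulfonate | C[C@@H]1C=C(OS(=O)(=O)C(F)(F)F)C1 | intermediate
10 | [(2R,6S)-2,6-dimethyl-10-phenyldecyl]zinc iodide | C[C@@H](CCCCc1ccccc1)CCC[C@@H](C)C[Zn]I | intermediate (not isolated)
11 | [(5S,9R)-5,9-dimethyl-10-[(3S)-3-methylcyclobut-1-en-1-yl]decyl]benzene | C[C@@H](CCCCc1ccccc1)CCC[C@@H](C)CC1=C[C@@H](C)C1 | intermediate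
12 | (4S)-6-[(2R,6S)-2,6-dimethyl-10-phenyldecyl]-6-methoxy-4-methyl-1,2-dioxan-3-ol (epimers at C3 and C6; ring numbered as in the target) | C[C@@H](CCCCc1ccccc1)CCC[C@@H](C)CC1(OC)C[C@H](C)C(O)OO1 | intermediate (not isolated)
13 | (4S)-6-[(2R,6S)-2,6-dimethyl-10-phenyldecyl]-3-methoxy-4-methyl-1,2-dioxan-6-ol (epimers at C3 and C6; ring numbered as in the target) | C[C@@H](CCCCc1ccccc1)CCC[C@@H](C)CC1(O)C[C@H](C)C(OC)OO1 | intermediate (not isolated)
14 | (4S)-6-[(2R,6S)-2,6-dimethyl-10-phenyldecyl]-3,6-dimethoxy-4-methyl-1,2-dioxane (epimers at C3 and C6) | C[C@@H](CCCCc1ccccc1)CCC[C@@H](C)CC1(OC)C[C@H](C)C(OC)OO1 | intermediate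
15 | (4S,6R)-6-[(2R,6S)-2,6-dimethyl-10-phenyldecyl]-3-methoxy-4,6-dimethyl-1,2-dioxane (C3 epimers) | C[C@@H](CCCCc1ccccc1)CCC[C@@H](C)C[C@]1(C)C[C@H](C)C(OC)OO1 | intermediate
16 | methyl 2-[(3S,4S,6R)-6-[(2R,6S)-2,6-dimethyl-10-phenyldecyl]-4,6-dimethyl-1,2-dioxan-3-yl]acetate | C[C@@H](CCCCc1ccccc1)CCC[C@@H](C)C[C@]1(C)C[C@H](C)[C@H](CC(=O)OC)OO1 | intermediate
17 | lithium 2-[(3S,4S,6R)-6-[(2R,6S)-2,6-dimethyl-10-phenyldecyl]-4,6-dimethyl-1,2-dioxan-3-yl]acetate | C[C@@H](CCCCc1ccccc1)CCC[C@@H](C)C[C@]1(C)C[C@H](C)[C@H](CC(=O)[O-])OO1.[Li+] | intermediate (not isolated)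
18 | 2-[(3S,4S,6R)-6-[(2R,6S)-2,6-dimethyl-10-phenyldecyl]-4,6-dimethyl-1,2-dioxan-3-yl]acetic acid | C[C@@H](CCCCc1ccccc1)CCC[C@@H](C)C[C@]1(C)C[C@H](C)[C@H](CC(=O)O)OO1 | target

**Summary**

Total step count: 10.
Longest linear sequence: 9 steps (steps 1–4 and 6–10, from 1).

Steps most likely to fail:

1. Step 8 (proposed new method). What may go wrong: reductive cleavage of the O–O bond by the organoaluminium, ionisation at the C3 acetal in competition with the C6 ketal, or loss of axial selectivity in the methyl transfer. Fallback, setting out from 14 and returning at 15: the carbon at C6 is brought in by a nucleophile class that is established for peroxycarbenium ions. Mukaiyama-type addition of 1-methoxy-1-(trimethylsilyloxy)ethene (1.1 equiv, TMSOTf, CH2Cl2, −78 °C) at the more easily ionised ketal carbon should give, with the same axial delivery, methyl 2-[(4S,6R)-6-[(2R,6S)-2,6-dimethyl-10-phenyldecyl]-3-methoxy-4-methyl-1,2-dioxan-6-yl]acetate F1. Saponification (LiOH, THF/H2O) gives 2-[(4S,6R)-6-[(2R,6S)-2,6-dimethyl-10-phenyldecyl]-3-methoxy-4-methyl-1,2-dioxan-6-yl]acetic acid F2, which N-hydroxypyridine-2-thione, DCC and DMAP (CH2Cl2, dark) convert into the Barton ester F3. Barton reductive decarboxylation (visible light, excess t-BuSH, benzene, rt) turns CH2CO2H into CH3 and gives 15; the thiol is used in excess so that hydrogen transfer outruns epoxide formation from the β-peroxy radical.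

2. Step 5. What may go wrong: insufficient discrimination between the enantiotopic α-methylene groups because the 3-methyl group is small, erosion of selectivity on external triflation, and loss of the volatile triflate. Fallback, setting out from 6 and returning at 11 (steps 5 and 6 are bypassed), with the C4 methyl centre taken from the chiral pool and the cyclobutene made by ring contraction. Iodine–lithium exchange (t-BuLi, Et2O, −78 °C) gives [(2S,6S)-2,6-dimethyl-10-phenyldecyl]lithium F4, which is added at −78 °C to commercial (S)-4-methyloxolan-2-one (O=C1C[C@H](C)CO1) to give (2S,6R,10S)-1-hydroxy-2,6,10-trimethyl-14-phenyltetradecan-4-one F5. NaBH4 reduction gives (2S,6R,10S)-2,6,10-trimethyl-14-phenyltetradecane-1,4-diol F6, and MsCl/Et3N gives the corresponding 1,4-diyl dimethanesulfonate F7. Na2S·9H2O in DMF closes (4S)-2-[(2R,6S)-2,6-dimethyl-10-phenyldecyl]-4-methylthiolane F8, and Oxone oxidises it to (4S)-2-[(2R,6S)-2,6-dimethyl-10-phenyldecyl]-4-methylthiolane 1,1-dioxide F9. Ramberg–Bäcklund ring contraction with in-situ α-halogenation (CBr2F2, KOH/Al2O3, t-BuOH/CH2Cl2) extrudes SO2 and gives cyclobutene 11 with the C4 centre untouched.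

3. Step 9. What may go wrong: attack on the wrong face of the C3 peroxycarbenium ion (1,2-induction by the adjacent C4 methyl working against the conformational control), or proton loss to the enol peroxide with erosion at C4. Fallback, setting out from 15 and returning at 18 (16 and 17 are bypassed): allyltrimethylsilane (TMSOTf or SnCl4, CH2Cl2, −78 °C), the π-nucleophile for which axial attack on six-membered oxocarbenium-type ions is best established, should give (3S,4S,6R)-6-[(2R,6S)-2,6-dimethyl-10-phenyldecyl]-4,6-dimethyl-3-(prop-2-en-1-yl)-1,2-dioxane F10. Ozonolysis of the terminal alkene with Me2S work-up (which does not reduce dialkyl peroxides) gives 2-[(3S,4S,6R)-6-[(2R,6S)-2,6-dimethyl-10-phenyldecyl]-4,6-dimethyl-1,2-dioxan-3-yl]acetaldehyde F11, and Pinnick oxidation (NaClO2, NaH2PO4, 2-methylbut-2-ene, t-BuOH/H2O) gives the target 18 directly.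

**Further compounds**

F1 | step 8 | methyl 2-[(4S,6R)-6-[(2R,6S)-2,6-dimethyl-10-phenyldecyl]-3-methoxy-4-methyl-1,2-dioxan-6-yl]acetate (ring numbered as in the target) | C[C@@H](CCCCc1ccccc1)CCC[C@@H](C)C[C@]1(CC(=O)OC)C[C@H](C)C(OC)OO1
F2 | step 8 | 2-[(4S,6R)-6-[(2R,6S)-2,6-dimethyl-10-phenyldecyl]-3-methoxy-4-methyl-1,2-dioxan-6-yl]acetic acid | C[C@@H](CCCCc1ccccc1)CCC[C@@H](C)C[C@]1(CC(=O)O)C[C@H](C)C(OC)OO1
F3 | step 8 | 2-thioxopyridin-1(2H)-yl 2-[(4S,6R)-6-[(2R,6S)-2,6-dimethyl-10-phenyldecyl]-3-methoxy-4-methyl-1,2-dioxan-6-yl]acetate (Barton ester) | C[C@@H](CCCCc1ccccc1)CCC[C@@H](C)C[C@]1(CC(=O)On2ccccc2=S)C[C@H](C)C(OC)OO1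
F4 | step 5 | [(2S,6S)-2,6-dimethyl-10-phenyldecyl]lithium | C[C@@H](CCCCc1ccccc1)CCC[C@@H](C)C[Li]
F5 | step 5 | (2S,6R,10S)-1-hydroxy-2,6,10-trimethyl-14-phenyltetradecan-4-one | C[C@@H](CCCCc1ccccc1)CCC[C@@H](C)CC(=O)C[C@H](C)CO
F6 | step 5 | (2S,6R,10S)-2,6,10-trimethyl-14-phenyltetradecane-1,4-diol (C4 epimers) | C[C@@H](CCCCc1ccccc1)CCC[C@@H](C)CC(O)C[C@H](C)CO
F7 | step 5 | (2S,6R,10S)-2,6,10-trimethyl-14-phenyltetradecane-1,4-diyl dimethanesulfonate (C4 epimers) | C[C@@H](CCCCc1ccccc1)CCC[C@@H](C)CC(OS(C)(=O)=O)C[C@H](C)COS(C)(=O)=O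
F8 | step 5 | (4S)-2-[(2R,6S)-2,6-dimethyl-10-phenyldecyl]-4-methylthiolane (C2 epimers) | C[C@@H](CCCCc1ccccc1)CCC[C@@H](C)CC1C[C@H](C)CS1
F9 | step 5 | (4S)-2-[(2R,6S)-2,6-dimethyl-10-phenyldecyl]-4-methylthiolane 1,1-dioxide (C2 epimers) | C[C@@H](CCCCc1ccccc1)CCC[C@@H](C)CC1C[C@H](C)CS1(=O)=O
F10 | step 9 | (3S,4S,6R)-6-[(2R,6S)-2,6-dimethyl-10-phenyldecyl]-4,6-dimethyl-3-(prop-2-en-1-yl)-1,2-dioxane | C[C@@H](CCCCc1ccccc1)CCC[C@@H](C)C[C@]1(C)C[C@H](C)[C@H](CC=C)OO1
F11 | step 9 | 2-[(3S,4S,6R)-6-[(2R,6S)-2,6-dimethyl-10-phenyldecyl]-4,6-dimethyl-1,2-dioxan-3-yl]acetaldehyde | C[C@@H](CCCCc1ccccc1)CCC[C@@H](C)C[C@]1(C)C[C@H](C)[C@H](CC=O)OO1
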